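The synthesis rests on cutting the bond between C2 of the pyran (C) ring and C1′ of the pyrogallol (B) ring. C2 is bonded to the ring oxygen O1, so a 2-ethoxy-2H-chromene of the A/C bicycle ionises to a 5,7-dialkoxybenzopyrylium ion with C2 as its electrophilic carbon. In the key step a chiral dihydroxy acid/lanthanide triflate pair transfers the whole tris(benzyloxy)phenyl group from boron to C2, forming this bond and the C2 stereocentre in one catalytic operation. The precursor is a racemic, flat chromene acetal that lacks the C3 oxygen; its C3=C4 alkene then receives that oxygen, which is inverted to cis under control of C2, acylated, and the benzyl groups are removed.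

Key step: step 4

Assumption: 5-bromo-1,2,3-tris(benzyloxy)benzene and 4-(benzyloxy)-3,5-dimethoxybenzoic acid are taken as catalogue compounds, and the antipode of the tartaric-acid-derived catalyst in step 4 is the one that delivers the (S)-chromene, its sense of induction to be confirmed on the first run.

Step 1
Reactants: 1 5,7-dihydroxycoumarin
Product: 2 5,7-bis(benzyloxy)coumarin
Conditions: BnBr, K2CO3, DMF, 60 °C
Reagents that add atoms: benzyl bromide, BrCc1ccccc1
Why: Williamson O-benzylation of both phenols with a carbonate base should proceed cleanly, because the lactone is untouched under anhydrous conditions and the pyranone-deactivated ring resists C-benzylation.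

Step 2
Reactants: 2 5,7-bis(benzyloxy)coumarin
Product: 4 racemic 2-ethoxy-5,7-bis(benzyloxy)-2H-chromene, via lactol 3 (not isolated)
Conditions: DIBAL-H, CH2Cl2, −78 °C; Rochelle salt work-up; crude lactol, EtOH, PPTS (cat.), 4 Å MS, rt
Reagents that add atoms: ethanol, CCO
Why: Low-temperature DIBAL-H half-reduction of the lactone should stop at the aluminium lactolate, and the derived 2H-chromen-2-ol should exchange its hydroxyl for ethoxy under mild acid through the stabilised 5,7-dialkoxybenzopyrylium ion (lactone-to-lactol reduction followed by acetalisation).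

Step 3
Reactants: 5 5-bromo-1,2,3-tris(benzyloxy)benzene
Product: 8 diethyl [3,4,5-tris(benzyloxy)phenyl]boronate, via aryllithium 6 (not isolated), via lithium triethoxyborate 7 (not isolated)
Conditions: n-BuLi, THF, −78 °C; B(OEt)3, −78 °C → rt; HCl (1 equiv, Et2O), 0 °C
Reagents that add atoms: triethyl borate, CCOB(OCC)OCC
Why: Bromine–lithium exchange at −78 °C should outrun benzylic deprotonation, the aryllithium is trapped by triethyl borate as the ate complex, and anhydrous HCl releases the diethyl boronate (borylation of an aryllithium).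

Step 4
Reactants: 4 racemic 2-ethoxy-5,7-bis(benzyloxy)-2H-chromene; 8 diethyl [3,4,5-tris(benzyloxy)phenyl]boronate
Product: 9 (2S)-5,7-bis(benzyloxy)-2-[3,4,5-tris(benzyloxy)phenyl]-2H-chromene
Conditions: tartaric-acid-derived dihydroxy acid mono-amide [4-(dibenzylamino)-2,3-dihydroxy-4-oxobutanoic acid, 10 mol%], Yb(OTf)3 (10 mol%), EtOAc, −20 → 4 °C
Reagents that add atoms: none
Why: The acid pair ionises acetal 4 to the 5,7-bis(benzyloxy)benzopyrylium ion while the chiral dihydroxy acid exchanges onto boron of 8, and coordination of the released ethoxide gives a chiral tetracoordinate boronate that transfers its aryl group to C2 within a contact ion pair (Petasis-type 1,2-transfer from an ate complex). The closest known reaction type is the enantioselective addition of aryl and alkenyl boronates to 2-alkoxy-2H-chromenes under chiral Brønsted acid/lanthanide triflate catalysis. No ring is closed. The new C2 stereocentre is under catalyst control by the tartaric-acid-derived ligand on boron, and because both enantiomers of 4 converge on the same planar cation the racemic acetal is fully usable. The step needs attack at C2 instead of C4 and one enantioface: the 5-benzyloxy group shields the peri position C4, and the boronate is held at the O1/C2 end of the cation where the ethoxide left. The only moderately nucleophilic trialkoxyaryl group is the main risk.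

Step 5
Reactants: 9 (2S)-5,7-bis(benzyloxy)-2-[3,4,5-tris(benzyloxy)phenyl]-2H-chromene
Product: 11 (2R,3S)-5,7-bis(benzyloxy)-2-[3,4,5-tris(benzyloxy)phenyl]chroman-3-ol (2,3-trans), via alkylborane 10 (not isolated)
Conditions: BH3·THF, THF, 0 °C → rt; then 3 M NaOH, 30% H2O2, 0 °C
Reagents that add atoms: hydrogen peroxide, OO
Why: In this hydroboration–oxidation boron should add to C3, away from the electron-rich and peri-hindered benzylic C4, on the face opposite the C2 aryl group, and oxidation with retention gives the 2,3-trans alcohol (C3 set by substrate control from C2).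

Step 6
Reactants: 11 (2R,3S)-5,7-bis(benzyloxy)-2-[3,4,5-tris(benzyloxy)phenyl]chroman-3-ol
Product: 12 (2R)-5,7-bis(benzyloxy)-2-[3,4,5-tris(benzyloxy)phenyl]chroman-3-one
Conditions: Dess–Martin periodinane, CH2Cl2, rt
Reagents that add atoms: none
Why: Dess–Martin oxidation under near-neutral conditions should convert the secondary alcohol into the ketone without enolising the C2 stereocentre.

Step 7
Reactants: 12 (2R)-5,7-bis(benzyloxy)-2-[3,4,5-tris(benzyloxy)phenyl]chroman-3-one
Product: 13 (2R,3R)-5,7-bis(benzyloxy)-2-[3,4,5-tris(benzyloxy)phenyl]chroman-3-ol (2,3-cis)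
Conditions: L-Selectride, THF, −78 °C; then H2O
Reagents that add atoms: none
Why: The bulky trialkylborohydride should attack the ketone from the face opposite the C2 aryl group, so the new C3–O bond ends cis to the aryl group (substrate-controlled diastereoselective reduction setting 3R).

Step 8
Reactants: 13 (2R,3R)-5,7-bis(benzyloxy)-2-[3,4,5-tris(benzyloxy)phenyl]chroman-3-ol; 14 4-(benzyloxy)-3,5-dimethoxybenzoic acid
Product: 15 (2R,3R)-5,7-bis(benzyloxy)-2-[3,4,5-tris(benzyloxy)phenyl]chroman-3-yl 4-(benzyloxy)-3,5-dimethoxybenzoate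
Conditions: DCC, DMAP (cat.), CH2Cl2, 0 °C → rt
Reagents that add atoms: none
Why: Steglich esterification should acylate the hindered axial secondary alcohol through the acylpyridinium ion with retention at C3.

Step 9
Reactants: 15 (2R,3R)-5,7-bis(benzyloxy)-2-[3,4,5-tris(benzyloxy)phenyl]chroman-3-yl 4-(benzyloxy)-3,5-dimethoxybenzoate
Product: 16 epigallocatechin 3-O-(3,5-di-O-methylgallate), (2R,3R)
Conditions: H2 (1 atm), 20% Pd(OH)2/C, THF/MeOH, rt, exclusion of air on work-up
Reagents that add atoms: none
Why: Hydrogenolysis over Pearlman's catalyst should remove all six benzyl ethers while the ester, the two methyl ethers and the cyclic C2–O1 ether are kept, and no stereocentre is touched.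

Compound list

1 | 5,7-dihydroxycoumarin (5,7-dihydroxy-2H-chromen-2-one) | O=C1C=Cc2c(O)cc(O)cc2O1 | starting material
2 | 5,7-bis(benzyloxy)coumarin | O=C1C=Cc2c(OCc3ccccc3)cc(OCc3ccccc3)cc2O1 | intermediate
3 | 5,7-bis(benzyloxy)-2H-chromen-2-ol (racemic lactol, not isolated) | OC1C=Cc2c(OCc3ccccc3)cc(OCc3ccccc3)cc2O1 | intermediate
4 | 2-ethoxy-5,7-bis(benzyloxy)-2H-chromene (racemic at C2) | CCOC1C=Cc2c(OCc3ccccc3)cc(OCc3ccccc3)cc2O1 | intermediate
5 | 5-bromo-1,2,3-tris(benzyloxy)benzene | Brc1cc(OCc2ccccc2)c(OCc2ccccc2)c(OCc2ccccc2)c1 | starting material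
6 | [3,4,5-tris(benzyloxy)phenyl]lithium (not isolated) | [Li]c1cc(OCc2ccccc2)c(OCc2ccccc2)c(OCc2ccccc2)c1 | intermediate
7 | lithium triethoxy[3,4,5-tris(benzyloxy)phenyl]borate (not isolated) | [Li+].CCO[B-](OCC)(OCC)c1cc(OCc2ccccc2)c(OCc2ccccc2)c(OCc2ccccc2)c1 | intermediate
8 | diethyl [3,4,5-tris(benzyloxy)phenyl]boronate | CCOB(OCC)c1cc(OCc2ccccc2)c(OCc2ccccc2)c(OCc2ccccc2)c1 | intermediate
9 | (2S)-5,7-bis(benzyloxy)-2-[3,4,5-tris(benzyloxy)phenyl]-2H-chromene (flav-3-ene) | C1=Cc2c(OCc3ccccc3)cc(OCc3ccccc3)cc2O[C@@H]1c1cc(OCc2ccccc2)c(OCc2ccccc2)c(OCc2ccccc2)c1 | intermediate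
10 | C3-borane (BH2 at C3, trans to the C2 aryl group) of the chroman (not isolated) | B[C@H]1Cc2c(OCc3ccccc3)cc(OCc3ccccc3)cc2O[C@@H]1c1cc(OCc2ccccc2)c(OCc2ccccc2)c(OCc2ccccc2)c1 | intermediate
11 | (2R,3S)-5,7-bis(benzyloxy)-2-[3,4,5-tris(benzyloxy)phenyl]chroman-3-ol (2,3-trans) | O[C@H]1Cc2c(OCc3ccccc3)cc(OCc3ccccc3)cc2O[C@@H]1c1cc(OCc2ccccc2)c(OCc2ccccc2)c(OCc2ccccc2)c1 | intermediate
12 | (2R)-5,7-bis(benzyloxy)-2-[3,4,5-tris(benzyloxy)phenyl]chroman-3-one | O=C1Cc2c(OCc3ccccc3)cc(OCc3ccccc3)cc2O[C@@H]1c1cc(OCc2ccccc2)c(OCc2ccccc2)c(OCc2ccccc2)c1 | intermediate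
13 | (2R,3R)-5,7-bis(benzyloxy)-2-[3,4,5-tris(benzyloxy)phenyl]chroman-3-ol (2,3-cis) | O[C@@H]1Cc2c(OCc3ccccc3)cc(OCc3ccccc3)cc2O[C@@H]1c1cc(OCc2ccccc2)c(OCc2ccccc2)c(OCc2ccccc2)c1 | intermediate
14 | 4-(benzyloxy)-3,5-dimethoxybenzoic acid | COc1cc(C(=O)O)cc(OC)c1OCc1ccccc1 | starting material
15 | (2R,3R)-5,7-bis(benzyloxy)-2-[3,4,5-tris(benzyloxy)phenyl]chroman-3-yl 4-(benzyloxy)-3,5-dimethoxybenzoate | COc1cc(C(=O)O[C@@H]2Cc3c(OCc4ccccc4)cc(OCc4ccccc4)cc3O[C@@H]2c2cc(OCc3ccccc3)c(OCc3ccccc3)c(OCc3ccccc3)c2)cc(OC)c1OCc1ccccc1 | intermediate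
16 | epigallocatechin 3-O-(3,5-di-O-methylgallate), (2R,3R) | COc1cc(C(=O)O[C@@H]2Cc3c(O)cc(O)cc3O[C@@H]2c2cc(O)c(O)c(O)c2)cc(OC)c1O | target

Total step count: 9
Longest linear sequence: 8 steps (steps 1, 2, 4, 5, 6, 7, 8, 9; step 3 prepares the second fragment)

Steps most likely to fail

Step 4. The aryl transfer may be slow, because the trialkoxyphenyl group on boron is only moderately nucleophilic and the 5,7-dialkoxybenzopyrylium ion is strongly stabilised. A loosely held ion pair may also erode the enantiofacial control or allow attack at C4. The fallback sets out from 5 and comes back at 9. Bromine–lithium exchange of 5, trapping with triisopropyl borate and aqueous acid should give [3,4,5-tris(benzyloxy)phenyl]boronic acid F1. This is added in a rhodium(I)/chiral diene catalysed asymmetric conjugate addition (dioxane/water, KOH cat.) to 5,7-bis(benzyloxy)-4H-chromen-4-one F2, itself made from purchased 5,7-dihydroxychromone with BnBr/K2CO3. The addition forms the same C2–aryl bond and should give (2S)-5,7-bis(benzyloxy)-2-[3,4,5-tris(benzyloxy)phenyl]chroman-4-one F3. Reduction with NaBH4 in THF/MeOH should give the chroman-4-ol F4 as a mixture at C4, and dehydration with catalytic p-TsOH in warm toluene should give flav-3-ene 9.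

Step 5. Boron may be delivered in part to C4, or the C3 borane may undergo β-alkoxy elimination with opening of the pyran ring before oxidation. The face of addition does not matter for the main route, since C3 becomes a ketone in step 6. The fallback sets out from 9 and comes back at 12. Epoxidation with dimethyldioxirane in acetone at −20 °C, anti to the C2 aryl group, should give the 3,4-epoxide of 9 with the oxirane oxygen trans to the aryl group F5. A catalytic Lewis acid (ZnBr2, CH2Cl2, −40 °C) should then trigger a Meinwald rearrangement: the oxirane opens at the A-ring-stabilised benzylic C4 and a 1,2-hydride shift from C3 gives ketone 12 directly.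

Step 6. The ketone formed has an acidic benzylic C2–H next to the carbonyl, so enolisation toward C2 may erase the C2 configuration, and the electron-rich enol may be oxidised further during oxidation or handling. The fallback sets out from 11 and comes back at 15. A Mitsunobu esterification of the trans alcohol 11 with acid 14 (PPh3, DIAD, THF, 0 °C) should give ester 15 directly with inversion at C3, so that neither ketone 12 nor alcohol 13 is needed and steps 7 and 8 are bypassed.

Further compounds

F1 | step 4 | [3,4,5-tris(benzyloxy)phenyl]boronic acid | OB(O)c1cc(OCc2ccccc2)c(OCc2ccccc2)c(OCc2ccccc2)c1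
F2 | step 4 | 5,7-bis(benzyloxy)-4H-chromen-4-one | O=C1C=COc2cc(OCc3ccccc3)cc(OCc3ccccc3)c12
F3 | step 4 | (2S)-5,7-bis(benzyloxy)-2-[3,4,5-tris(benzyloxy)phenyl]chroman-4-one | O=C1C[C@@H](c3cc(OCc4ccccc4)c(OCc4ccccc4)c(OCc4ccccc4)c3)Oc2cc(OCc3ccccc3)cc(OCc3ccccc3)c12
F4 | step 4 | (2S)-5,7-bis(benzyloxy)-2-[3,4,5-tris(benzyloxy)phenyl]chroman-4-ol (mixture at C4) | OC1C[C@@H](c3cc(OCc4ccccc4)c(OCc4ccccc4)c(OCc4ccccc4)c3)Oc2cc(OCc3ccccc3)cc(OCc3ccccc3)c12
F5 | step 5 | 3,4-epoxide of 9, oxirane oxygen trans to the C2 aryl group | O1[C@H]2[C@@H]1c1c(OCc3ccccc3)cc(OCc3ccccc3)cc1O[C@@H]2c1cc(OCc2ccccc2)c(OCc2ccccc2)c(OCc2ccccc2)c1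
F0 | step 6 | none | none
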